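The D of three new flasks was wanted at 25 min, so I asked first how long G lasted in each.

| setting | elm | dawn | summer | noon |
|---|---|---|---|---|
| G | 0.17 M | 0.15 M | 0.25 M | 0.40 M |
| remark | run made earlier |  |  |  |
| time |  | 25 min | 25 min | 25 min |

elm run (percent of the G charged)

| time / min | D / % | G / % |
|---|---|---|
| 2.50 | 26.8 | 66.0 |
| 5.00 | 50.4 | 41.7 |
| 8.00 | 69.5 | 17.5 |
| 10.0 | 78.0 | 9.7 |
| 12.0 | 84.9 | 6.9 |
| 15.0 | 86.5 | 1.6 |

(standard deviation of a reading: 1 percentage point)

- "hardly changes" means that all values lie within two and a half points (for a concentration: within two and a half percent of the largest)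

- [D] at the end for dawn, summer, noon, in this order
- the shape of the row from first to last (falls, then rises / hardly changes / rises all the way / rises, then falls / falls all the way)

From the elm run I read k, the first-order constant of G loss by every route. Over the first interval, k was 0.166 /min at a mean G of 0.141 M. From 5.00 min to 10.0 min it was 0.292 /min at a mean G of 0.0437 M, so k was higher where G was lower. That is the pattern of Michaelis-Menten saturation, in which k equals a free constant kf divided by one plus G/K, and the ceiling rate Vmax is kf times K. These two readings, with their scatter, gave Vmax = 0.0376 M/min, kf = 0.441 /min and K = 0.0853 M.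

At the start, this slowing divides kf by 2.76 in dawn, 3.93 in summer and 5.69 in noon. Added up over a run, the slowing costs roughly the charge over Vmax, on top of a first-order time of 10.4 min to fall to 1.00% of the charge. That makes 14.4 min for dawn, 17.0 min for summer and 21.0 min for noon. This clearing time, the time G needs to fall to 1.00% of its charge, is what I carried forward. Noon's stood 4.04 min inside the run.

The forecast gave 0.13 M, 0.215 M and 0.335 M, rises all the way, from a K of 0.08 M and a Vmax of 0.034 M/min, near my values but not equal to them. It said: “All three runs therefore finish.”

The flasks gave 0.134 M, 0.217 M and 0.331 M, rises all the way.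

    G ⇌ L (K = 30.0, k = 0.0230 /min)
    G → D, rate k2*[G]/(1 + ([G]/sat2)) (0.0860 M, k = 0.360 /min)

At 25.0 min, noon held 0.36% of its G, under the 1.00% that I had reckoned for it at its clearing time of 21.0 min, earlier in the run. Summer's clearing time was 17.0 min, and the same reckoning, taken to the 8.30% of G that summer held at 12.5 min, gives 11.7 min.

(All runs were computed with made-up constants, noise included.)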